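## Retrosynthetic overview

1. The target is (4R,5R,9S,10R,13S)-15-acetoxylabd-8(17)-en-18-oic acid: a trans-decalin with the CO2H equatorial at C4 (anti to the angular methyl), an equatorial side chain at C9 and an exocyclic methylene at C8. CO2H ⇐ CHO ⇐ CH=N–NMe2.
2. Both rings are closed in one enantioselective, Brønsted-acid-catalysed bicyclization of an acyclic triene hydrazone: C4–C5 (ring A) first, then C9–C10 (ring B), ended by an allylsilane that leaves only the 8(17)-alkene.
3. The triene comes from an enynol, Me3SiCH2Cu and a chiral iodide (syn-carbocupration/alkylation makes the C9–C11 bond and the Z allylsilane).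
4. The enynol comes from geranylacetone. The iodide (C11–C15, carrying C13) comes from 3-methylglutaric anhydride by organocatalytic desymmetrization.

Assumption: the (DHQD)2AQN series is taken to give the (S)-hemiester and the (S,S)-IDPi the 5R,10R series; if either sense is the opposite, the pseudo-enantiomeric or mirror-image catalyst is used and nothing else changes.

## Route

Step 1
Reactants: 1 3-methylglutaric anhydride
Product: 2 (3S)-5-methoxy-3-methyl-5-oxopentanoic acid
Conditions: (DHQD)2AQN (10 mol%), MeOH (10 equiv), Et2O, −40 °C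
Reagents that add atoms: methanol, CO
Why: Cinchona-alkaloid-catalysed desymmetrizing alcoholysis of a prochiral cyclic anhydride (general-base organocatalysis); the catalyst selects one of the two enantiotopic carbonyl groups and so sets the methyl-bearing carbon (future C13) as S.

Step 2
Reactants: 2 (3S)-5-methoxy-3-methyl-5-oxopentanoic acid
Product: 3 methyl (3S)-5-hydroxy-3-methylpentanoate
Conditions: BH3·SMe2 (1.1 equiv), THF, 0 °C to rt; MeOH quench
Reagents that add atoms: none
Why: Chemoselective borane reduction of a carboxylic acid in the presence of an ester; the stereocenter is not touched.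

Step 3
Reactants: 3 methyl (3S)-5-hydroxy-3-methylpentanoate
Product: 4 methyl (3R)-5-iodo-3-methylpentanoate
Conditions: I2, PPh3, imidazole, CH2Cl2, 0 °C to rt
Reagents that add atoms: iodine, II
Why: Appel-type iodination of a primary alcohol; the descriptor changes from S to R only because iodine changes the CIP priorities.

Step 4
Reactants: 5 (5E)-6,10-dimethylundeca-5,9-dien-2-one (geranylacetone)
Product: 7 (5E)-6,10-dimethylundeca-5,9-dien-1-yne, via enol phosphate 6 (not isolated)
Conditions: LiN(iPr)2 (1.05 equiv), THF, −78 °C; ClP(O)(OEt)2, −78 °C to rt; then LiN(iPr)2 (2.3 equiv), −78 °C to rt; H2O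
Reagents that add atoms: none
Why: Negishi methyl ketone to terminal alkyne conversion: the kinetic enolate is O-phosphorylated and the enol phosphate undergoes base-induced elimination, leaving the E alkene untouched.

Step 5
Reactants: 7 (5E)-6,10-dimethylundeca-5,9-dien-1-yne
Product: 8 (2E,6E)-2,6-dimethylundeca-2,6-dien-10-yn-1-ol
Conditions: SeO2 (0.3 equiv), tBuOOH (2.5 equiv), salicylic acid (0.1 equiv), CH2Cl2, 0 °C to rt, stopped at partial conversion, 7 recycled
Reagents that add atoms: tert-butyl hydroperoxide, CC(C)(C)OO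
Why: SeO2/tBuOOH allylic oxidation (ene reaction, then [2,3]-sigmatropic shift) hydroxylates the E-methyl group of the terminal isopropylidene unit, giving the E allylic alcohol.

Step 6
Reactants: 8 (2E,6E)-2,6-dimethylundeca-2,6-dien-10-yn-1-ol; 4 methyl (3R)-5-iodo-3-methylpentanoate
Product: 11 methyl (3S,6Z,10E,14E)-16-hydroxy-3,11,15-trimethyl-7-[(trimethylsilyl)methyl]hexadeca-6,10,14-trienoate, via chloromagnesium alkoxide 9 (not isolated), via alkenylcopper species 10 (not isolated)
Conditions: MeMgCl (1.0 equiv), Et2O, −20 °C; Me3SiCH2MgCl, CuBr·SMe2 (1.5 equiv each), Et2O/Me2S, −20 to 0 °C; then 4 (1.3 equiv), HMPA, P(OEt)3, −20 °C to rt; aq. NH4Cl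
Reagents that add atoms: (trimethylsilyl)methylmagnesium chloride, C[Si](C)(C)C[Mg]Cl
Why: Normant syn-carbocupration puts Me3SiCH2 on the internal alkyne carbon and copper on the terminal carbon cis to it, and alkylation of the alkenylcopper by the primary iodide goes with retention, so the allylsilane forms as the single 6Z isomer (C7 trans to C11) that ring B closure needs.

Step 7
Reactants: 11 methyl (3S,6Z,10E,14E)-16-hydroxy-3,11,15-trimethyl-7-[(trimethylsilyl)methyl]hexadeca-6,10,14-trienoate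
Product: 12 (2E,6E,10Z,14S)-2,6,14-trimethyl-10-[(trimethylsilyl)methyl]hexadeca-2,6,10-triene-1,16-diol
Conditions: LiAlH4, Et2O, 0 °C; Fieser work-up
Reagents that add atoms: none
Why: Hydride reduction of the ester to the primary alcohol; alkenes and the allylsilane are inert.

Step 8
Reactants: 12 (2E,6E,10Z,14S)-2,6,14-trimethyl-10-[(trimethylsilyl)methyl]hexadeca-2,6,10-triene-1,16-diol
Product: 14 (3S,6Z,10E,14E,16E)-16-(2,2-dimethylhydrazinylidene)-3,11,15-trimethyl-7-[(trimethylsilyl)methyl]hexadeca-6,10,14-trien-1-ol, via enal 13 (not isolated)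
Conditions: MnO2 (15 equiv), CH2Cl2, rt; filter; Me2NNH2 (1.5 equiv), MgSO4, CH2Cl2, rt
Reagents that add atoms: 1,1-dimethylhydrazine, CN(C)N
Why: MnO2 oxidizes only the allylic alcohol, and the enal condenses 1,2 with the hydrazine to the E hydrazone (a 1-amino-1-azadiene).

Step 9
Reactants: 14 (3S,6Z,10E,14E,16E)-16-(2,2-dimethylhydrazinylidene)-3,11,15-trimethyl-7-[(trimethylsilyl)methyl]hexadeca-6,10,14-trien-1-ol
Product: 15 (3S,6Z,10E,14E,16E)-16-(2,2-dimethylhydrazinylidene)-3,11,15-trimethyl-7-[(trimethylsilyl)methyl]hexadeca-6,10,14-trien-1-yl acetate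
Conditions: Ac2O, pyridine, DMAP (cat.), CH2Cl2, 0 °C
Reagents that add atoms: acetic anhydride, CC(=O)OC(C)=O
Why: DMAP-catalysed acetylation of the primary alcohol; the N,N-dimethylhydrazone has no N–H and is not acylated.

Step 10
Reactants: 15 (3S,6Z,10E,14E,16E)-16-(2,2-dimethylhydrazinylidene)-3,11,15-trimethyl-7-[(trimethylsilyl)methyl]hexadeca-6,10,14-trien-1-yl acetate
Product: 17 (3S)-5-[(1S,4aR,5R,8aR)-5-formyl-5,8a-dimethyl-2-methylidenedecahydronaphthalen-1-yl]-3-methylpentyl acetate, via bicyclic hydrazone 16 (not isolated)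
Conditions: (S,S)-IDPi (BINOL-derived imidodiphosphorimidate, 3,3′-aryl groups, N-triflyl core; 5 mol%), (CF3)2CHOH (3 equiv), CH2Cl2, −40 to −20 °C; then aq. oxalic acid, Et2O, rt
Reagents that add atoms: water, O
Why: Proposed new method: an umpolung cation–olefin bicyclization in which the ion-paired chiral acid protonates the electron-rich 1-amino-1-azadiene at its terminal carbon C3 (the site where such azadienes take electrophiles) to give an N,N-dimethylazoalkenium (vinyldiazenium) ion that is electrophilic at C4 like an azoalkene in conjugate addition; C5=C10 then attacks C4 and the Z allylsilane closes ring B and loses silicon to give only the 8(17)-alkene, the chair–chair array with the E alkene and Z allylsilane giving the trans ring fusion and the equatorial C9 side chain (9S), the planar CH=N–N+Me2 arm (formed with N syn to C3 because the anion relays the proton from N–H to C3 in the s-cis conformer) being forced equatorial so that the methyl is axial (4R), and the confined anion on the protonated face choosing the face of C4 (5R,10R), while the acidity buffered by the basic hydrazone spares the allylsilane from protodesilylation; the closest known reaction types are IDPi-catalysed polyene cyclizations, allylsilane-terminated cation–olefin cyclizations and conjugate additions to azoalkenes, and the mild two-phase hydrolysis then frees the aldehyde.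

Step 11
Reactants: 17 (3S)-5-[(1S,4aR,5R,8aR)-5-formyl-5,8a-dimethyl-2-methylidenedecahydronaphthalen-1-yl]-3-methylpentyl acetate
Product: 18 (1R,4aR,5S,8aR)-5-[(3S)-5-acetoxy-3-methylpentyl]-1,4a-dimethyl-6-methylidenedecahydronaphthalene-1-carboxylic acid (the target)
Conditions: NaClO2, NaH2PO4, 2-methyl-2-butene, tBuOH/H2O, rt
Reagents that add atoms: sodium chlorite, [Na+].[O-]Cl=O
Why: Pinnick oxidation converts the hindered, non-epimerizable aldehyde into the acid; 2-methyl-2-butene scavenges HOCl so the exocyclic alkene and the acetate survive.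

## Compound list

1 | 3-methylglutaric anhydride (4-methyloxane-2,6-dione) | CC1CC(=O)OC(=O)C1 | starting material
2 | (3S)-5-methoxy-3-methyl-5-oxopentanoic acid | OC(=O)C[C@H](C)CC(=O)OC | intermediate
3 | methyl (3S)-5-hydroxy-3-methylpentanoate | OCC[C@H](C)CC(=O)OC | intermediate
4 | methyl (3R)-5-iodo-3-methylpentanoate | ICC[C@H](C)CC(=O)OC | intermediate
5 | (5E)-6,10-dimethylundeca-5,9-dien-2-one (geranylacetone) | CC(=O)CC/C=C(\C)CCC=C(C)C | starting material
6 | diethyl (5E)-6,10-dimethylundeca-1,5,9-trien-2-yl phosphate | C=C(CC/C=C(\C)CCC=C(C)C)OP(=O)(OCC)OCC | intermediate (not isolated)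
7 | (5E)-6,10-dimethylundeca-5,9-dien-1-yne | C#CCC/C=C(\C)CCC=C(C)C | intermediate
8 | (2E,6E)-2,6-dimethylundeca-2,6-dien-10-yn-1-ol | C#CCC/C=C(\C)CC/C=C(\C)CO | intermediate
9 | chloromagnesium (2E,6E)-2,6-dimethylundeca-2,6-dien-10-yn-1-olate | C#CCC/C=C(\C)CC/C=C(\C)CO[Mg]Cl | intermediate (not isolated)
10 | (1Z,5E,9E)-alkenylcopper (monovalent copper) from syn addition of Me3SiCH2Cu to 9, Cu cis to CH2SiMe3 | [Cu]/C=C(\C[Si](C)(C)C)CC/C=C(\C)CC/C=C(\C)CO[Mg]Cl | intermediate (not isolated)
11 | methyl (3S,6Z,10E,14E)-16-hydroxy-3,11,15-trimethyl-7-[(trimethylsilyl)methyl]hexadeca-6,10,14-trienoate | COC(=O)C[C@@H](C)CC/C=C(\C[Si](C)(C)C)CC/C=C(\C)CC/C=C(\C)CO | intermediate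
12 | (2E,6E,10Z,14S)-2,6,14-trimethyl-10-[(trimethylsilyl)methyl]hexadeca-2,6,10-triene-1,16-diol | OCC[C@@H](C)CC/C=C(\C[Si](C)(C)C)CC/C=C(\C)CC/C=C(\C)CO | intermediate
13 | (2E,6E,10Z,14S)-16-hydroxy-2,6,14-trimethyl-10-[(trimethylsilyl)methyl]hexadeca-2,6,10-trienal | OCC[C@@H](C)CC/C=C(\C[Si](C)(C)C)CC/C=C(\C)CC/C=C(\C)C=O | intermediate (not isolated)
14 | (3S,6Z,10E,14E,16E)-16-(2,2-dimethylhydrazinylidene)-3,11,15-trimethyl-7-[(trimethylsilyl)methyl]hexadeca-6,10,14-trien-1-ol | OCC[C@@H](C)CC/C=C(\C[Si](C)(C)C)CC/C=C(\C)CC/C=C(\C)/C=N/N(C)C | intermediate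
15 | (3S,6Z,10E,14E,16E)-16-(2,2-dimethylhydrazinylidene)-3,11,15-trimethyl-7-[(trimethylsilyl)methyl]hexadeca-6,10,14-trien-1-yl acetate | CC(=O)OCC[C@@H](C)CC/C=C(\C[Si](C)(C)C)CC/C=C(\C)CC/C=C(\C)/C=N/N(C)C | intermediate
16 | (3S)-5-[(1S,4aR,5R,8aR)-5-[(E)-(2,2-dimethylhydrazinylidene)methyl]-5,8a-dimethyl-2-methylidenedecahydronaphthalen-1-yl]-3-methylpentyl acetate | C=C1CC[C@@H]2[C@](C)(CCC[C@@]2(C)/C=N/N(C)C)[C@H]1CC[C@H](C)CCOC(C)=O | intermediate (not isolated)
17 | (3S)-5-[(1S,4aR,5R,8aR)-5-formyl-5,8a-dimethyl-2-methylidenedecahydronaphthalen-1-yl]-3-methylpentyl acetate | C=C1CC[C@@H]2[C@](C)(CCC[C@@]2(C)C=O)[C@H]1CC[C@H](C)CCOC(C)=O | intermediate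
18 | (1R,4aR,5S,8aR)-5-[(3S)-5-acetoxy-3-methylpentyl]-1,4a-dimethyl-6-methylidenedecahydronaphthalene-1-carboxylic acid; (4R,5R,9S,10R,13S)-15-acetoxylabd-8(17)-en-18-oic acid | C=C1CC[C@@H]2[C@](C)(CCC[C@@]2(C)C(=O)O)[C@H]1CC[C@H](C)CCOC(C)=O | target

## Step count and risks

Total: 11 steps. Longest linear sequence: 9 steps (1 to 18, steps 1–3 and then steps 6–11). The geranylacetone branch (5 to 8, steps 4 and 5) is 2 steps and joins at step 6.

**Step 10 (the proposed new bicyclization).** Protonation at C3 may not compete with unproductive N-protonation, and the axial/equatorial choice at C4 and the enantioselectivity are unproven. The fallback uses known chemistry, sets out from 11 and comes back at 17. Sharpless epoxidation of 11 (Ti(OiPr)4, L-(+)-diethyl tartrate, tBuOOH, 4 Å sieves, CH2Cl2, −20 °C) is hydroxyl-directed, so only the allylic alkene reacts, and gives the (2S,3S)-epoxy alcohol F1. TBSCl and imidazole give the silyl ether F2. MeAlCl2 in CH2Cl2 at −78 °C brings about the known epoxide-initiated, allylsilane-terminated bicyclization; anti opening at C4 of the E-derived epoxide through a chair–chair array puts CH2OTBS equatorial and gives the 3β-alcohol F3. PhOC(S)Cl, pyridine and DMAP give the thionocarbonate F4, and Bu3SnH with AIBN in toluene at 90 °C removes the C3 oxygen to give the deoxy ester F5. LiAlH4 gives the primary alcohol F6, Ac2O and pyridine the acetate F7, and Bu4NF the neopentyl alcohol F8. Dess–Martin periodinane then returns to aldehyde 17.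

**Step 6 (carbocupration and alkylation).** Alkylation of alkenylcoppers by functionalized primary iodides can be low-yielding. The fallback sets out from 8 and 4 and comes back at 11. The carbocupration is run as in the route but quenched with I2 to give the alkenyl iodide F9 with retention. Iodide 4 is converted with Zn dust and LiCl in THF into the alkylzinc iodide F10. Negishi coupling of F9 with F10 under PdCl2(dppf) catalysis gives 11.

**Step 5 (terminal allylic oxidation).** Site selectivity between the two trisubstituted alkenes and the propargylic position may be poor. The fallback avoids allylic oxidation, sets out from 7 and comes back at 8. NBS in THF/H2O gives the terminal bromohydrin F11, and K2CO3 in MeOH closes it to the epoxide F12. HIO4 cleaves F12 to the aldehyde F13. The stabilized ylide Ph3P=C(CH3)CO2Et gives the E ester F14, and iBu2AlH reduces it to 8.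

## Further compounds

F1 | step 10 | methyl (3S,6Z,10E)-13-[(2S,3S)-3-(hydroxymethyl)-3-methyloxiran-2-yl]-3,11-dimethyl-7-[(trimethylsilyl)methyl]trideca-6,10-dienoate | COC(=O)C[C@@H](C)CC/C=C(\C[Si](C)(C)C)CC/C=C(\C)CC[C@@H]1O[C@@]1(C)CO
F2 | step 10 | methyl (3S,6Z,10E)-13-[(2S,3S)-3-{[(tert-butyldimethylsilyl)oxy]methyl}-3-methyloxiran-2-yl]-3,11-dimethyl-7-[(trimethylsilyl)methyl]trideca-6,10-dienoate | COC(=O)C[C@@H](C)CC/C=C(\C[Si](C)(C)C)CC/C=C(\C)CC[C@@H]1O[C@@]1(C)CO[Si](C)(C)C(C)(C)C
F3 | step 10 | methyl (3S)-5-[(1S,4aR,5R,6S,8aR)-5-{[(tert-butyldimethylsilyl)oxy]methyl}-6-hydroxy-5,8a-dimethyl-2-methylidenedecahydronaphthalen-1-yl]-3-methylpentanoate | C=C1CC[C@@H]2[C@](C)(CC[C@H](O)[C@@]2(C)CO[Si](C)(C)C(C)(C)C)[C@H]1CC[C@H](C)CC(=O)OC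
F4 | step 10 | O-phenyl thionocarbonate of F3 at the C6 hydroxyl (labdane C3) | C=C1CC[C@@H]2[C@](C)(CC[C@H](OC(=S)Oc3ccccc3)[C@@]2(C)CO[Si](C)(C)C(C)(C)C)[C@H]1CC[C@H](C)CC(=O)OC
F5 | step 10 | methyl (3S)-5-[(1S,4aR,5R,8aR)-5-{[(tert-butyldimethylsilyl)oxy]methyl}-5,8a-dimethyl-2-methylidenedecahydronaphthalen-1-yl]-3-methylpentanoate | C=C1CC[C@@H]2[C@](C)(CCC[C@@]2(C)CO[Si](C)(C)C(C)(C)C)[C@H]1CC[C@H](C)CC(=O)OC
F6 | step 10 | (3S)-5-[(1S,4aR,5R,8aR)-5-{[(tert-butyldimethylsilyl)oxy]methyl}-5,8a-dimethyl-2-methylidenedecahydronaphthalen-1-yl]-3-methylpentan-1-ol | C=C1CC[C@@H]2[C@](C)(CCC[C@@]2(C)CO[Si](C)(C)C(C)(C)C)[C@H]1CC[C@H](C)CCO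
F7 | step 10 | (3S)-5-[(1S,4aR,5R,8aR)-5-{[(tert-butyldimethylsilyl)oxy]methyl}-5,8a-dimethyl-2-methylidenedecahydronaphthalen-1-yl]-3-methylpentyl acetate | C=C1CC[C@@H]2[C@](C)(CCC[C@@]2(C)CO[Si](C)(C)C(C)(C)C)[C@H]1CC[C@H](C)CCOC(C)=O
F8 | step 10 | (3S)-5-[(1S,4aR,5R,8aR)-5-(hydroxymethyl)-5,8a-dimethyl-2-methylidenedecahydronaphthalen-1-yl]-3-methylpentyl acetate | C=C1CC[C@@H]2[C@](C)(CCC[C@@]2(C)CO)[C@H]1CC[C@H](C)CCOC(C)=O
F9 | step 6 | (2E,6E,10Z)-11-iodo-2,6-dimethyl-10-[(trimethylsilyl)methyl]undeca-2,6,10-trien-1-ol | I/C=C(\C[Si](C)(C)C)CC/C=C(\C)CC/C=C(\C)CO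
F10 | step 6 | [(3R)-5-methoxy-3-methyl-5-oxopentyl]zinc iodide | COC(=O)C[C@@H](C)CC[Zn]I
F11 | step 5 | (6E)-3-bromo-2,6-dimethylundec-6-en-10-yn-2-ol (racemic at C3) | C#CCC/C=C(\C)CCC(Br)C(C)(C)O
F12 | step 5 | 2,2-dimethyl-3-[(3E)-3-methyloct-3-en-7-yn-1-yl]oxirane (racemic) | C#CCC/C=C(\C)CCC1OC1(C)C
F13 | step 5 | (4E)-4-methylnon-4-en-8-ynal | C#CCC/C=C(\C)CCC=O
F14 | step 5 | ethyl (2E,6E)-2,6-dimethylundeca-2,6-dien-10-ynoate | C#CCC/C=C(\C)CC/C=C(\C)C(=O)OCC
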